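The numbers of this flask come from no measurement.

We have to decide within the hour whether this partner charge is worth running, so we need to know what share of each portion reaches target.

solid substrate 0.50 M; partner 0.650 M (in portions, 3); time 12 min; the portions of partner follow each other after 12 s, the first at the start

    partner → decomposed reagent (k1 = 0.047 s⁻¹)
    solid substrate ⇌ dissolved substrate, rate k2*(cs2 - [dissolved substrate]) while solid is left; crystals form when [dissolved substrate] > cs2 (cs2 = 0.18 M, k2 = 1.7 s⁻¹)
    partner → side product (k3 = 0.65 s⁻¹)
    dissolved substrate + partner → target (k4 = 2.0 M⁻¹ s⁻¹)

- why nothing more happens at 12 min, or that something still does (for what has run out or reacted, a solid counts together with what of it has only dissolved) (it is still moving / the partner has run out first / all of the solid substrate has reacted)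
- part of the solid substrate that has turned into other species by 12 min (what has only dissolved does not count)
- how much target there is at 12 min, in percent of the solid substrate charged

- solid substrate is a solid; its amount is given per volume of the solution
- at the start none of the solid substrate is in solution
- what has only dissolved of solid substrate counts as not reacted
- the reaction counts as stopped when no species that holds the solid substrate changes by six tenths of a point or more over the second half of the time
- run time (flask): 12 min

We reckon up a ladder of times, fastest first. Dissolution refills the solution in 0.588 s. Partner lives 0.946 s in saturated solution, longer but of like size, so as a rough step we take the dissolved substrate as keeping up with the partner present. The gap between portions is 12 s, about 12.7 partner lifetimes, so each portion decays before the next arrives, and the solution refills in between.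

Within a portion, partner decays in a pseudo-first-order way, and dividing one route's rate by the total removes both time and partner concentration. With partner at half its portion, the balance of dissolution against reaction puts dissolved substrate at 0.160 M. The route to target then runs at 0.319 s⁻¹, slower than the 0.697 s⁻¹ of the two losses. This gives 31.4%, the capture share: the fraction of partner that becomes target rather than side product or decomposed reagent.

Captured partner plus saturated solution takes 0.384 M, less than the solid substrate charged, so solid remains and the outcome is the partner has run out first. Target is the one product made from the substrate, so we expect 40.8% target and 40.8% conversion. We expect both to lean high: the first portion starts in a solution with none of the substrate dissolved, not at the 0.160 M we used.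

The forecast says the partner has run out first, with conversion and yield each 38% (35% to 41%), a little below our figure, on the grounds that “roughly a third of each portion becomes target”.

The simulation gives the partner has run out first, with 0% of the partner left, conversion 38.3% and target 38.3% at 12 min, which is 2.5 percentage points under our figure.

The neighbouring flask keeps the partner charge but holds 0.85 M of solid substrate. Reckoned the same way, the capture share stays 31.4%, so it should make the same 0.204 M of target, which against the larger charge is 24.0%. That neighbouring flask gives 22.5% target at 12.0 min, with 0% of its partner left, 21.2% of its substrate dissolved and 56.3% still solid.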